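14 % of target in Monday's run against 13 % in Friday's, both at 0.833 min, with 3.5 equiv and 5.5 equiv of first nucleophile: that pair starts the dispute over this flask.

the same everywhere: starting material 0.43 M
- Monday's: first nucleophile 3.5 equiv; second nucleophile 1.2 equiv (fed, over 10 min); run made earlier; the fed solution adds 0.10 times the starting volume
- Friday's: first nucleophile 5.5 equiv; second nucleophile 1.2 equiv (fed, over 10 min); run made earlier; the fed solution adds 0.10 times the starting volume
- Saturday's: first nucleophile 2.5 equiv; second nucleophile 2.4 equiv (fed, over 10 min); run made earlier; the fed solution adds 0.10 times the starting volume
- flask: first nucleophile 2.50 equiv; second nucleophile 1.20 equiv (fed, over 10 min); the fed solution adds 0.10 times the starting volume; time 10 min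

| run | time / min | target / % | idle adduct / % |
|---|---|---|---|
| Monday's | 0.500 | 9 | 13 |
| Monday's | 0.833 | 14 | 13 |
| Monday's | 1.50 | 21 | 18 |
| Monday's | 3.00 | 38 | 25 |
| Monday's | 6.00 | 43 | 24 |
| Friday's | 0.500 | 7 | 12 |
| Friday's | 0.833 | 13 | 15 |
| Friday's | 1.50 | 23 | 20 |
| Friday's | 3.00 | 36 | 29 |
| Friday's | 6.00 | 45 | 24 |
| Saturday's | 1.33 | 17 | 18 |
| Saturday's | 2.50 | 24 | 21 |
| Saturday's | 4.00 | 31 | 23 |
| Saturday's | 5.00 | 27 | 22 |
| Saturday's | 6.00 | 30 | 21 |

(each reading ± 2 percentage points)

- a species is counted by the starting material in it: one idle adduct counts as two
- amounts and yields of target count idle adduct too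
- charges are per starting volume, the dose included; the dosed solution carries all of it
- in an amount of target, one idle adduct counts as one target
- the concentration of target that is asked is that of its free form alone

- concentration of target (only what is free in solution) at 10 min, in M
- concentration of idle adduct at 10 min, in M
- concentration of other capture product at 10 min, in M

The forecaster takes Monday's and Friday's runs as a match, “so its order is about zero and the flask should follow them”, and closes the balance on the charge at the end of the dose. This gives 0.143 M of free target, 0.041 M of idle adduct and 0.166 M of other capture product.

I read the same pair differently. My view is that the departure of starting material is the rate-limiting step, first order in its concentration, and that the two capturing nucleophiles share what leaves. By 0.833 min the feed has delivered 0.100 equiv of second nucleophile, far less than Monday's first nucleophile, so I take early target as the whole capture. Its mean gives a clock k, the fraction lost per minute, of 0.174 min⁻¹.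

After 10 min this leaves 17.5 % of the charge uncaptured, free or held in idle adduct: call this share U. With the whole charge standing at 0.391 M after dilution, and keeping the forecast's target and adduct, I get 0.138 M of other capture product, less than the forecast.

The flask gives 0.142 M of free target, 0.0270 M of idle adduct and 0.143 M of other capture product.

    starting material ⇌ intermediate (K = 0.110, k = 0.00360 s⁻¹)
    first nucleophile + intermediate → target (k = 1.50 M⁻¹ s⁻¹)
    second nucleophile + intermediate → other capture product (k = 14.0 M⁻¹ s⁻¹)
    starting material + target ⇌ idle adduct, settled at all times (K = 3.70 M⁻¹)
    intermediate → side product (k = 3.10 × 10⁻⁴ s⁻¹)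
    second nucleophile → decomposition product (k = 6.40 × 10⁻⁶ s⁻¹)

At 10 min target 43.4 % and other capture product 36.6 % leave U at 20.0 %, against my 17.5 %. A balance with no free starting material, the forecast's way of closing it, holds for this flask at 100 min, with starting material 0 %, idle adduct 0 %, target 47.9 % and other capture product 52.1 %. For the neighbouring flask with 2.00 equiv of second nucleophile, the same U puts target plus other capture product at 82.5 %. That flask gives 81.3 %, split as 34.9 % and 46.4 %, with free starting material at 13.1 %.

All runs are simulated with constants of no real substance; the scatter is artificial.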